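## Retrosynthetic overview

1. Target ⇐ hydrogenolysis of its tris(benzyl ether) ⇐ BF3-mediated SN1 cyclodehydration of a 1,4-diaryl-2,3-dimethylbutane-1,4-diol. The oxolane ring is formed last and both benzylic centres are set under thermodynamic control.
2. Diol ⇐ aryllithium of the side-chain fragment + all-cis 5-aryl-3,4-dimethyl-γ-lactone (lactone ring opened), then ketone reduction.
3. Lactone ⇐ syn-hydrogenation of an (S)-5-aryl-3,4-dimethylbutenolide anti to the aryl group. C5 relays its chirality to both methyl centres and is itself inverted in line 1.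
4. Key C–C bond (first ring): butenolide ⇐ enantioselective Ni/Cr reductive coupling of a (Z)-β-triflyloxy enoate, acting as a β-acylvinyl anion (d3, reversed polarity), with 4-(benzyloxy)benzaldehyde.
5. Side-chain fragment ⇐ Ir-catalysed asymmetric hydrogenation of an (E)-1,2-diarylpropene ⇐ carboalumination/cross-coupling of an aryl alkyne.

Assumption: 2-(benzyloxy)-5-bromobenzaldehyde is taken as a catalogue compound (otherwise one benzylation of 5-bromosalicylaldehyde is added).
Assumption: ligand A = N-[2-(4-isopropyl-4,5-dihydro-1,3-oxazol-2-yl)-6-methylphenyl]methanesulfonamide is taken as whichever enantiomer leads to Re-face addition in step 2, to be assigned by a test reaction.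
Assumption: ligand B = (S)-4-tert-butyl-2-[2-(di-o-tolylphosphanyl)phenyl]-4,5-dihydro-1,3-oxazole is taken to give the (R)-alkane in step 6, as it does with (E)-1,2-diphenylpropene; its antipode is used if the sense is opposite.
Locants: in the oxolane, C2 carries the 4-oxyphenyl ring and C5 the ring with the side chain.

## Route

Step 1
Reactants: 1 methyl 2-methyl-3-oxobutanoate
Product: 2 methyl (2Z)-2-methyl-3-{[(trifluoromethyl)sulfonyl]oxy}but-2-enoate
Conditions: Tf2O (1.3 equiv), satd aq LiOH, toluene, 5 °C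
Reagents that add atoms: trifluoromethanesulfonic anhydride (Tf2O), O=S(=O)(OS(=O)(=O)C(F)(F)F)C(F)(F)F
Why: O-triflation of the lithium-chelated (Z)-enolate of the β-keto ester (enol triflate formation) puts triflate and ester cis, the geometry needed later for lactonisation.

Step 2
Reactants: 2 methyl (2Z)-2-methyl-3-{[(trifluoromethyl)sulfonyl]oxy}but-2-enoate; 3 4-(benzyloxy)benzaldehyde
Product: 5 (5S)-5-[4-(benzyloxy)phenyl]-3,4-dimethylfuran-2(5H)-one, via silyl ether 4 (not isolated)
Conditions: CrCl2 (10 mol %), ligand A (11 mol %), Et3N (20 mol %), NiCl2(dmp) (2 mol %; dmp = 2,9-dimethyl-1,10-phenanthroline), Mn powder (2 equiv), Me3SiCl (2 equiv), LiCl (2 equiv), MeCN, rt; then 1 M HCl, THF, rt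
Reagents that add atoms: none
Why: Proposed new method: zerovalent nickel inserts into the electron-poor C–OTf bond, the alkenyl group passes to trivalent chromium held in the chiral oxazoline–sulfonamide pocket, and this β-(methoxycarbonyl)alkenylchromium (a β-acylvinyl anion, a d3 reversed-polarity synthon) adds to the Re face of aldehyde 3, so two inherently electrophilic carbons are joined and C5 is set (S), while Me3SiCl and Mn turn the chromium over and the acidic work-up lets the (Z)-γ-hydroxy ester lactonise without base (base would racemise C5 through the furanolate); the closest known chemistry is the catalytic asymmetric Nozaki–Hiyama–Kishi alkenylation with β-iodoacrylates and the racemic Ni/Cr butenolide synthesis from (Z)-β-halo enoates.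

Step 3
Reactants: 5 (5S)-5-[4-(benzyloxy)phenyl]-3,4-dimethylfuran-2(5H)-one
Product: 6 (3R,4S,5R)-5-[4-(benzyloxy)phenyl]-3,4-dimethyldihydrofuran-2(3H)-one (all-cis)
Conditions: H2 (3 atm), 5% Rh/Al2O3, EtOAc, rt
Reagents that add atoms: none
Why: Heterogeneous syn-hydrogenation delivers both hydrogens to the face of the planar butenolide opposite the C5 aryl group, so the two methyl groups end up cis to each other (and to the aryl) with absolute configuration relayed from C5, a known outcome for 5-aryl-3,4-dimethylbutenolides on rhodium, which spares benzyl ethers and the benzylic lactone C–O bond.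

Step 4
Reactants: 7 2-(benzyloxy)-5-bromobenzaldehyde
Product: 8 1-(benzyloxy)-4-bromo-2-ethynylbenzene
Conditions: dimethyl (1-diazo-2-oxopropyl)phosphonate (1.3 equiv), K2CO3 (2 equiv), MeOH, 0 °C to rt
Reagents that add atoms: dimethyl (1-diazo-2-oxopropyl)phosphonate, CC(=O)C(=[N+]=[N-])P(=O)(OC)OC
Why: Ohira–Bestmann (Seyferth–Gilbert) homologation converts the aryl aldehyde into the terminal alkyne under mild base that leaves the aryl bromide and benzyl ether untouched.

Step 5
Reactants: 8 1-(benzyloxy)-4-bromo-2-ethynylbenzene; 9 1-(benzyloxy)-4-iodobenzene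
Product: 11 1-(benzyloxy)-2-{(1E)-1-[4-(benzyloxy)phenyl]prop-1-en-2-yl}-4-bromobenzene, via alkenylalane 10 (not isolated)
Conditions: Me3Al (2 equiv), Cp2ZrCl2 (0.2 equiv), CH2Cl2, 0 °C to rt; then 9, Pd(PPh3)4 (5 mol %), ZnCl2 (0.3 equiv), THF, rt
Reagents that add atoms: trimethylaluminium (Me3Al), C[Al](C)C
Why: Zirconium-catalysed carboalumination adds methyl and aluminium syn across the alkyne with methyl on the aryl-bearing carbon, and the Negishi-type cross-coupling of the alkenylalane with the aryl iodide (which reacts in preference to the aryl bromide) proceeds with retention, giving only the (E)-alkene.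

Step 6
Reactants: 11 1-(benzyloxy)-2-{(1E)-1-[4-(benzyloxy)phenyl]prop-1-en-2-yl}-4-bromobenzene
Product: 12 1-(benzyloxy)-2-{(2R)-1-[4-(benzyloxy)phenyl]propan-2-yl}-4-bromobenzene
Conditions: H2 (50 bar), [Ir(cod)(ligand B)][B(3,5-(CF3)2C6H3)4] (1 mol %), CH2Cl2, rt
Reagents that add atoms: none
Why: Iridium–phosphinooxazoline asymmetric hydrogenation of an unfunctionalised (E)-trisubstituted 1,2-diarylpropene sets the benzylic methyl stereocentre (R) by catalyst-controlled face selection and tolerates the aryl bromide and benzyl ethers.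

Step 7
Reactants: 12 1-(benzyloxy)-2-{(2R)-1-[4-(benzyloxy)phenyl]propan-2-yl}-4-bromobenzene; 6 (3R,4S,5R)-5-[4-(benzyloxy)phenyl]-3,4-dimethyldihydrofuran-2(3H)-one
Product: 15 (1R,2S,3R)-1-[4-(benzyloxy)phenyl]-4-{4-(benzyloxy)-3-[(2R)-1-[4-(benzyloxy)phenyl]propan-2-yl]phenyl}-2,3-dimethylbutane-1,4-diol (both C4 epimers), via aryllithium 13 (not isolated), via lithium hemiketal alkoxide 14 (not isolated)
Conditions: 12 (1.15 equiv), n-BuLi (1.1 equiv), THF, −78 °C; 6 (1.0 equiv), −78 °C; then AcOH (1.2 equiv), CeCl3·7H2O, NaBH4, MeOH, −40 to 0 °C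
Reagents that add atoms: none
Why: Bromine–lithium exchange and 1,2-addition of the aryllithium to the lactone stop at the tetrahedral lithium hemiketal at −78 °C, and buffered Luche reduction of the ring-opened hydroxy ketone gives the diol without enolising the α-methyl centre; the three centres from 6 are untouched and the new carbinol forms as a mixture that step 8 corrects.

Step 8
Reactants: 15 (1R,2S,3R)-1-[4-(benzyloxy)phenyl]-4-{4-(benzyloxy)-3-[(2R)-1-[4-(benzyloxy)phenyl]propan-2-yl]phenyl}-2,3-dimethylbutane-1,4-diol (both C4 epimers)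
Product: 16 (2S,3S,4R,5R)-2-[4-(benzyloxy)phenyl]-5-{4-(benzyloxy)-3-[(2R)-1-[4-(benzyloxy)phenyl]propan-2-yl]phenyl}-3,4-dimethyloxolane
Conditions: BF3·OEt2 (1.5 equiv), CH2Cl2, −40 °C to rt
Reagents that add atoms: none
Why: BF3 ionises the p-alkoxybenzylic C–O bonds (SN1 cyclodehydration), and because ring opening to the benzylic cation is reversible both benzylic centres equilibrate to the most stable 2,3-trans-3,4-cis-4,5-trans arrangement with each aryl anti to its neighbouring methyl, which inverts the relay centre C2 and sets C5 while the methyl-bearing C3 and C4 never become cationic.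

Step 9
Reactants: 16 (2S,3S,4R,5R)-2-[4-(benzyloxy)phenyl]-5-{4-(benzyloxy)-3-[(2R)-1-[4-(benzyloxy)phenyl]propan-2-yl]phenyl}-3,4-dimethyloxolane
Product: 17 4-[(2S,3S,4R,5R)-5-{4-hydroxy-3-[(2R)-1-(4-hydroxyphenyl)propan-2-yl]phenyl}-3,4-dimethyloxolan-2-yl]phenol (CNP0232576.1)
Conditions: H2 (1 atm), 10% Pd/C, EtOAc/MeOH, rt
Reagents that add atoms: none
Why: Hydrogenolysis of the three aryl benzyl ethers on palladium under mild neutral conditions, stopped at full conversion, leaves the oxolane benzylic C–O bonds and all five stereocentres intact.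

## Compound list

1 | methyl 2-methyl-3-oxobutanoate | CC(=O)C(C)C(=O)OC | starting material
2 | methyl (2Z)-2-methyl-3-{[(trifluoromethyl)sulfonyl]oxy}but-2-enoate | COC(=O)/C(C)=C(/C)OS(=O)(=O)C(F)(F)F | intermediate
3 | 4-(benzyloxy)benzaldehyde | O=Cc1ccc(OCc2ccccc2)cc1 | starting material
4 | methyl (2Z,4S)-4-[4-(benzyloxy)phenyl]-2,3-dimethyl-4-[(trimethylsilyl)oxy]but-2-enoate | COC(=O)/C(C)=C(/C)[C@@H](O[Si](C)(C)C)c1ccc(OCc2ccccc2)cc1 | intermediate
5 | (5S)-5-[4-(benzyloxy)phenyl]-3,4-dimethylfuran-2(5H)-one | CC1=C(C)C(=O)O[C@H]1c1ccc(OCc2ccccc2)cc1 | intermediate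
6 | (3R,4S,5R)-5-[4-(benzyloxy)phenyl]-3,4-dimethyldihydrofuran-2(3H)-one | C[C@H]1[C@@H](C)C(=O)O[C@H]1c1ccc(OCc2ccccc2)cc1 | intermediate
7 | 2-(benzyloxy)-5-bromobenzaldehyde | O=Cc1cc(Br)ccc1OCc1ccccc1 | starting material
8 | 1-(benzyloxy)-4-bromo-2-ethynylbenzene | C#Cc1cc(Br)ccc1OCc1ccccc1 | intermediate
9 | 1-(benzyloxy)-4-iodobenzene | Ic1ccc(OCc2ccccc2)cc1 | starting material
10 | [(1E)-2-[2-(benzyloxy)-5-bromophenyl]prop-1-en-1-yl]dimethylalane | C/C(=C\[Al](C)C)c1cc(Br)ccc1OCc1ccccc1 | intermediate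
11 | 1-(benzyloxy)-2-{(1E)-1-[4-(benzyloxy)phenyl]prop-1-en-2-yl}-4-bromobenzene | C/C(=C\c1ccc(OCc2ccccc2)cc1)c1cc(Br)ccc1OCc1ccccc1 | intermediate
12 | 1-(benzyloxy)-2-{(2R)-1-[4-(benzyloxy)phenyl]propan-2-yl}-4-bromobenzene | C[C@H](Cc1ccc(OCc2ccccc2)cc1)c1cc(Br)ccc1OCc1ccccc1 | intermediate
13 | {4-(benzyloxy)-3-[(2R)-1-[4-(benzyloxy)phenyl]propan-2-yl]phenyl}lithium | [Li]c1ccc(OCc2ccccc2)c([C@H](C)Cc2ccc(OCc3ccccc3)cc2)c1 | intermediate
14 | lithium (3R,4S,5R)-2-{4-(benzyloxy)-3-[(2R)-1-[4-(benzyloxy)phenyl]propan-2-yl]phenyl}-5-[4-(benzyloxy)phenyl]-3,4-dimethyloxolan-2-olate (C2 epimers) | C[C@H]1[C@@H](C)C(O[Li])(c2ccc(OCc3ccccc3)c([C@H](C)Cc3ccc(OCc4ccccc4)cc3)c2)O[C@H]1c1ccc(OCc2ccccc2)cc1 | intermediate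
15 | (1R,2S,3R)-1-[4-(benzyloxy)phenyl]-4-{4-(benzyloxy)-3-[(2R)-1-[4-(benzyloxy)phenyl]propan-2-yl]phenyl}-2,3-dimethylbutane-1,4-diol (both C4 epimers) | OC(c1ccc(OCc2ccccc2)c([C@H](C)Cc2ccc(OCc3ccccc3)cc2)c1)[C@H](C)[C@H](C)[C@@H](O)c1ccc(OCc2ccccc2)cc1 | intermediate
16 | (2S,3S,4R,5R)-2-[4-(benzyloxy)phenyl]-5-{4-(benzyloxy)-3-[(2R)-1-[4-(benzyloxy)phenyl]propan-2-yl]phenyl}-3,4-dimethyloxolane | C[C@H]1[C@@H](C)[C@H](c2ccc(OCc3ccccc3)c([C@H](C)Cc3ccc(OCc4ccccc4)cc3)c2)O[C@@H]1c1ccc(OCc2ccccc2)cc1 | intermediate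
17 | 4-[(2S,3S,4R,5R)-5-{4-hydroxy-3-[(2R)-1-(4-hydroxyphenyl)propan-2-yl]phenyl}-3,4-dimethyloxolan-2-yl]phenol | C[C@@H]1[C@H](C)[C@@H](c2ccc(O)cc2)O[C@H]1c1ccc(O)c([C@H](C)Cc2ccc(O)cc2)c1 | target

## Step count and risks

Total steps: 9. Longest linear sequence: 6 steps (1, 2, 3, 7, 8, 9; the side-chain branch 4, 5, 6, 7, 8, 9 is equally long).

Three steps most likely to fail:

Step 2. The enantioselective Ni/Cr coupling is untested on a tetrasubstituted β-triflyloxy enoate; pinacol coupling of 3 or low ee are the likely failures. The fallback sets out from 3 and returns at 5. ProPhenol/Me2Zn-catalysed addition of propyne to 3 gives (1S)-1-[4-(benzyloxy)phenyl]but-2-yn-1-ol F1. MeMgCl with catalytic CuI in refluxing THF then adds methyl to the alkyne carbon next to the alkoxide (anti-carbomagnesiation through the magnesium chelate), CO2 traps the alkenylmagnesium, and acidification gives (2Z,4S)-4-[4-(benzyloxy)phenyl]-4-hydroxy-2,3-dimethylbut-2-enoic acid F2, which lactonises to 5.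

Step 3. The tetrasubstituted alkene may be slow, and over-reduction (benzylic C–O cleavage, arene saturation) may compete. The fallback sets out from 5 and returns at 6. Conjugate reduction with [(Ph3P)CuH]6 (5 mol %) and PhMe2SiH in toluene delivers hydride to C4 anti to the aryl group and gives {[(4S,5R)-5-[4-(benzyloxy)phenyl]-3,4-dimethyl-4,5-dihydrofuran-2-yl]oxy}(dimethyl)phenylsilane F3. Kinetic protonation with AcOH in THF at −78 °C from the face opposite the C4 methyl then gives 6.

Step 8. Equilibration of the benzyl ethers may stop short of full inversion at C2, or elimination may erode the methyl centres. The fallback sets out from 15 and returns at 17. MsCl/Et3N (CH2Cl2, 0 °C) closes the ring without equilibration to the C2/C5-epimeric (3S,4R)-2-[4-(benzyloxy)phenyl]-5-{4-(benzyloxy)-3-[(2R)-1-[4-(benzyloxy)phenyl]propan-2-yl]phenyl}-3,4-dimethyloxolane F4. Hydrogenolysis (H2, Pd/C) gives the C2/C5-epimeric 4-[(3S,4R)-5-{4-hydroxy-3-[(2R)-1-(4-hydroxyphenyl)propan-2-yl]phenyl}-3,4-dimethyloxolan-2-yl]phenol F5. Catalytic HCl in MeOH at rt then equilibrates the benzylic centres through ring-opened p-quinone methides, which the free para-hydroxy groups make much easier, to 17.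

Further compounds
F1 | step 2 | (1S)-1-[4-(benzyloxy)phenyl]but-2-yn-1-ol | CC#C[C@@H](O)c1ccc(OCc2ccccc2)cc1
F2 | step 2 | (2Z,4S)-4-[4-(benzyloxy)phenyl]-4-hydroxy-2,3-dimethylbut-2-enoic acid | OC(=O)/C(C)=C(/C)[C@@H](O)c1ccc(OCc2ccccc2)cc1
F3 | step 3 | {[(4S,5R)-5-[4-(benzyloxy)phenyl]-3,4-dimethyl-4,5-dihydrofuran-2-yl]oxy}(dimethyl)phenylsilane | C[C@H]1C(C)=C(O[Si](C)(C)c2ccccc2)O[C@H]1c1ccc(OCc2ccccc2)cc1
F4 | step 8 | (3S,4R)-2-[4-(benzyloxy)phenyl]-5-{4-(benzyloxy)-3-[(2R)-1-[4-(benzyloxy)phenyl]propan-2-yl]phenyl}-3,4-dimethyloxolane (C2/C5 epimers) | C[C@H]1[C@@H](C)C(c2ccc(OCc3ccccc3)c([C@H](C)Cc3ccc(OCc4ccccc4)cc3)c2)OC1c1ccc(OCc2ccccc2)cc1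
F5 | step 8 | 4-[(3S,4R)-5-{4-hydroxy-3-[(2R)-1-(4-hydroxyphenyl)propan-2-yl]phenyl}-3,4-dimethyloxolan-2-yl]phenol (C2/C5 epimers) | C[C@H]1[C@@H](C)C(c2ccc(O)c([C@H](C)Cc3ccc(O)cc3)c2)OC1c1ccc(O)cc1
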